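**Retrosynthetic overview**

1. Feature: in the upper 5-deoxyflavan unit, C4 is a diarylmethine that joins C4a of benzo ring A (whose ortho carbon C8a carries O1) to C8' of ring D of the epiafzelechin unit. This is the β-carbon of a chalcone-type enone after 1,4-addition of an ortho-hydroxyaryl nucleophile, and the enone carbonyl carbon is C2.
2. Target 21 ⇐ hexabenzyl ether 20 (hydrogenolysis) ⇐ 4H-chromene 18 (hydroboration–oxidation of C2=C3 anti to the C4 substituent sets C2 and C3).
3. 18 ⇐ enone 10 + boronic acid 15: rhodium/chiral-diene 1,4-addition forms C4–C4a and sets C4, then cyclodehydration forms O1–C2 and closes ring C.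
4. 10 ⇐ aldehyde 7 + 4'-(benzyloxy)acetophenone 8 (Claisen–Schmidt); 7 ⇐ (−)-epiafzelechin 1 (benzylation, C8 bromination, Br/Li exchange–DMF); 15 ⇐ 4-bromoresorcinol 11.
5. Ring order: rings D, E and F arrive intact in 1, rings A and B as intact arenes in 15 and 8; ring C is the only ring built (step 8).

Key step: step 8

Remark: the target is read as guibourtinidol-(4α→8)-epiafzelechin, upper unit 2R,3S,4S (2,3-trans-3,4-trans), lower unit 2R,3R. Rings A/B/C belong to the upper unit and D/E/F to the lower unit, and primed locants denote the lower unit. (−)-Epiafzelechin is assumed to be purchasable as the natural 2R,3R compound. The choice of the (R,R) diene is a prediction from the usual quadrant model; its enantiomer is equally accessible.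

**Route**

Step 1
Reactants: 1 (−)-epiafzelechin
Product: 2 5,7,4'-tri-O-benzylepiafzelechin
Conditions: BnBr (3.3 equiv), K2CO3 (4 equiv), degassed DMF, 0 °C to rt, argon
Reagents that add atoms: benzyl bromide, BrCc1ccccc1
Why: Williamson etherification in which K2CO3 ionises only the three phenols, so the secondary 3-OH stays free and C2/C3 are not touched.

Step 2
Reactants: 2 5,7,4'-tri-O-benzylepiafzelechin
Product: 3 3,5,7,4'-tetra-O-benzylepiafzelechin
Conditions: NaH (1.5 equiv), BnBr (1.3 equiv), Bu4NI (5 mol %), THF/DMF, 0 °C to rt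
Reagents that add atoms: benzyl bromide, BrCc1ccccc1
Why: Williamson etherification of the secondary alkoxide; the phenols are already capped, so only O3 reacts and no stereocentre is affected.

Step 3
Reactants: 3 3,5,7,4'-tetra-O-benzylepiafzelechin
Product: 4 8-bromo-3,5,7,4'-tetra-O-benzylepiafzelechin
Conditions: NBS (1.05 equiv), CH2Cl2, −78 °C to 0 °C
Reagents that add atoms: N-bromosuccinimide, BrN1C(=O)CCC1=O
Why: Electrophilic aromatic bromination of the triply oxygenated ring D, which is far more electron-rich than ring E; in 5,7-di-O-benzylflavan ethers C8 is the position that reacts first at low temperature with one equivalent.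

Step 4
Reactants: 4 8-bromo-3,5,7,4'-tetra-O-benzylepiafzelechin
Product: 7 3,5,7,4'-tetra-O-benzylepiafzelechin-8-carbaldehyde, via 8-lithio arene 5 (not isolated), via hemiaminal alkoxide 6 (not isolated)
Conditions: n-BuLi (1.2 equiv), THF, −78 °C; DMF (5 equiv), −78 to 0 °C; 1 M HCl
Reagents that add atoms: N,N-dimethylformamide, CN(C)C=O
Why: Bromine–lithium exchange followed by Bouveault formylation; exchange at −78 °C outruns benzylic deprotonation, and the tetrahedral adduct collapses to the aldehyde on acidic work-up.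

Step 5
Reactants: 7 3,5,7,4'-tetra-O-benzylepiafzelechin-8-carbaldehyde; 8 4'-(benzyloxy)acetophenone
Product: 10 (E)-1-[4-(benzyloxy)phenyl]-3-(3,5,7,4'-tetra-O-benzylepiafzelechin-8-yl)prop-2-en-1-one, via aldol adduct 9 (not isolated)
Conditions: KOH (2 equiv, 50% aq), EtOH/THF 1:1, rt to 40 °C
Reagents that add atoms: none
Why: Claisen–Schmidt condensation of a non-enolisable aldehyde with a methyl ketone; E1cB dehydration of the aldol should give the thermodynamically favoured (E)-enone.

Step 6
Reactants: 11 4-bromoresorcinol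
Product: 12 5-(benzyloxy)-2-bromophenol
Conditions: BnBr (1.0 equiv), K2CO3 (1.1 equiv), acetone, rt to 50 °C
Reagents that add atoms: benzyl bromide, BrCc1ccccc1
Why: Williamson etherification with one equivalent of electrophile; the hydroxyl para to bromine is less hindered and its phenoxide more nucleophilic than the one flanked by bromine, so monobenzylation there should predominate (regioisomer and bis-ether removed by chromatography).

Step 7
Reactants: 12 5-(benzyloxy)-2-bromophenol
Product: 15 (4-benzyloxy-2-hydroxyphenyl)boronic acid, via dilithio phenoxide 13 (not isolated), via triisopropoxyborate 14 (not isolated)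
Conditions: n-BuLi (2.2 equiv), THF, −78 to −40 °C; B(OiPr)3 (3 equiv), −78 °C to rt; 1 M HCl, 0 °C
Reagents that add atoms: triisopropyl borate, CC(C)OB(OC(C)C)OC(C)C; water, O
Why: Lithiation–borylation: the first equivalent of base forms the phenoxide, the second effects bromine–lithium exchange, and the aryllithium is trapped by the borate and hydrolysed, the way 2-hydroxyphenylboronic acid is made from 2-bromophenol.

Step 8
Reactants: 10 (E)-1-[4-(benzyloxy)phenyl]-3-(3,5,7,4'-tetra-O-benzylepiafzelechin-8-yl)prop-2-en-1-one; 15 (4-benzyloxy-2-hydroxyphenyl)boronic acid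
Product: 18 (4S)-7-benzyloxy-2-[4-(benzyloxy)phenyl]-4-(3,5,7,4'-tetra-O-benzylepiafzelechin-8-yl)-4H-chromene, via ketone 16 (not isolated), via hemiketal 17 (not isolated)
Conditions: [Rh(C2H4)2Cl]2 (5 mol %), (R,R)-Ph-bod* [(1R,4R)-2,5-diphenylbicyclo[2.2.2]octa-2,5-diene] (11 mol %), KOH (0.5 equiv), 15 (3 equiv, in portions), dioxane/H2O 10:1, 50 °C; then p-TsOH·H2O (10 mol %), 4 Å MS, toluene, rt, argon
Reagents that add atoms: none
Why: KOH and the diene turn the chloride-bridged rhodium dimer into a hydroxorhodium species that transmetalates with 15, inserts the enone C=C so that ring A is delivered to the β-carbon (C4–C4a bond), and is released by hydrolysis of the oxa-π-allylrhodium as ketone 16; this is the Hayashi–Miyaura asymmetric 1,4-addition of arylboronic acids to chalcone-type enones. The ortho-phenol of 16 then adds to the aryl ketone in a 6-exo-trig hemiketalisation to 17 (O1–C2 bond, ring C), and acid-catalysed loss of water through the 2-aryl oxocarbenium ion gives the enol ether, as is known for β-(2-hydroxyaryl) ketones. The one new stereocentre, C4, is set by the catalyst: the aroyl arm on the α-carbon turns away from the phenyl group on the neighbouring coordinated olefin of the (R,R) ligand and the (E)-geometry puts ring D into the opposite open quadrant, which corresponds to 4S and should override the remote stereocentres of the lower unit. The step needs 1,4- over 1,2-addition, which arylrhodium species show with enones, and C–C bond formation before O–C closure, which holds because only the boron-bearing carbon transmetalates and the ortho-hydroxyl can reach the carbonyl only once C4–C4a exists. The 2,6-dioxygenated ring D slows insertion, so the highly active diene catalyst and an excess of 15 (against protodeboronation) are used.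

Step 9
Reactants: 18 (4S)-7-benzyloxy-2-[4-(benzyloxy)phenyl]-4-(3,5,7,4'-tetra-O-benzylepiafzelechin-8-yl)-4H-chromene
Product: 20 hexa-O-benzyl guibourtinidol-(4α→8)-epiafzelechin (upper 3-OH free; 2R,3S,4S), via C3-borane 19 (not isolated)
Conditions: BH3·SMe2 (3 equiv), THF, 0 °C to rt; then 3 M NaOH, 30% H2O2, 0 °C to rt
Reagents that add atoms: hydrogen peroxide, OO
Why: Brown hydroboration–oxidation of the enol ether: boron goes to C3 (β to O1), H and B add syn from the face opposite the bulky C4 substituent, and oxidation with retention should give the 2,3-trans-3,4-trans alcohol, so C3 (S) and C2 (R) are relayed from C4.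

Step 10
Reactants: 20 hexa-O-benzyl guibourtinidol-(4α→8)-epiafzelechin
Product: 21 guibourtinidol-(4α→8)-epiafzelechin (CNP0110462.3)
Conditions: H2 (1 atm), Pd(OH)2/C (20 wt %), THF/MeOH/H2O 20:20:1, rt
Reagents that add atoms: none
Why: Hydrogenolysis of the six benzyl ethers; at 1 atm and room temperature the cyclic benzylic C2–O1 bonds and the C4–C8' bond of flavan oligomers should be retained, and no stereocentre is affected.

**Compound list**

1 | (−)-epiafzelechin, (2R,3R) | Oc1ccc([C@H]2Oc3cc(O)cc(O)c3C[C@H]2O)cc1 | starting material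
2 | 5,7,4'-tri-O-benzylepiafzelechin | c1ccccc1COc1ccc([C@H]2Oc3cc(OCc4ccccc4)cc(OCc4ccccc4)c3C[C@H]2O)cc1 | intermediate
3 | 3,5,7,4'-tetra-O-benzylepiafzelechin | c1ccccc1COc1ccc([C@H]2Oc3cc(OCc4ccccc4)cc(OCc4ccccc4)c3C[C@H]2OCc2ccccc2)cc1 | intermediate
4 | 8-bromo-3,5,7,4'-tetra-O-benzylepiafzelechin | c1ccccc1COc1ccc([C@H]2Oc3c(Br)c(OCc4ccccc4)cc(OCc4ccccc4)c3C[C@H]2OCc2ccccc2)cc1 | intermediate
5 | 8-lithio-3,5,7,4'-tetra-O-benzylepiafzelechin | c1ccccc1COc1ccc([C@H]2Oc3c([Li])c(OCc4ccccc4)cc(OCc4ccccc4)c3C[C@H]2OCc2ccccc2)cc1 | intermediate (not isolated)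
6 | lithium alkoxide of the 8-[(dimethylamino)(hydroxy)methyl] adduct (carbinol centre undefined) | c1ccccc1COc1ccc([C@H]2Oc3c(C(O[Li])N(C)C)c(OCc4ccccc4)cc(OCc4ccccc4)c3C[C@H]2OCc2ccccc2)cc1 | intermediate (not isolated)
7 | 3,5,7,4'-tetra-O-benzylepiafzelechin-8-carbaldehyde | c1ccccc1COc1ccc([C@H]2Oc3c(C=O)c(OCc4ccccc4)cc(OCc4ccccc4)c3C[C@H]2OCc2ccccc2)cc1 | intermediate
8 | 4'-(benzyloxy)acetophenone | CC(=O)c1ccc(OCc2ccccc2)cc1 | starting material
9 | 1-[4-(benzyloxy)phenyl]-3-hydroxy-3-(3,5,7,4'-tetra-O-benzylepiafzelechin-8-yl)propan-1-one (carbinol centre undefined) | O=C(CC(O)c1c(OCc2ccccc2)cc(OCc2ccccc2)c2c1O[C@H](c1ccc(OCc3ccccc3)cc1)[C@H](OCc1ccccc1)C2)c1ccc(OCc2ccccc2)cc1 | intermediate (not isolated)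
10 | (E)-1-[4-(benzyloxy)phenyl]-3-(3,5,7,4'-tetra-O-benzylepiafzelechin-8-yl)prop-2-en-1-one | O=C(/C=C/c1c(OCc2ccccc2)cc(OCc2ccccc2)c2c1O[C@H](c1ccc(OCc3ccccc3)cc1)[C@H](OCc1ccccc1)C2)c1ccc(OCc2ccccc2)cc1 | intermediate
11 | 4-bromoresorcinol | Oc1ccc(Br)c(O)c1 | starting material
12 | 5-(benzyloxy)-2-bromophenol | Oc1cc(OCc2ccccc2)ccc1Br | intermediate
13 | lithium 5-(benzyloxy)-2-lithiophenoxide | [Li]Oc1cc(OCc2ccccc2)ccc1[Li] | intermediate (not isolated)
14 | dilithium salt of [4-(benzyloxy)-2-oxidophenyl]triisopropoxyborate | [Li+].[Li]Oc1cc(OCc2ccccc2)ccc1[B-](OC(C)C)(OC(C)C)OC(C)C | intermediate (not isolated)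
15 | (4-benzyloxy-2-hydroxyphenyl)boronic acid | OB(O)c1ccc(OCc2ccccc2)cc1O | intermediate
16 | (3S)-3-[4-(benzyloxy)-2-hydroxyphenyl]-1-[4-(benzyloxy)phenyl]-3-(3,5,7,4'-tetra-O-benzylepiafzelechin-8-yl)propan-1-one | O=C(C[C@@H](c1ccc(OCc2ccccc2)cc1O)c1c(OCc2ccccc2)cc(OCc2ccccc2)c2c1O[C@H](c1ccc(OCc3ccccc3)cc1)[C@H](OCc1ccccc1)C2)c1ccc(OCc2ccccc2)cc1 | intermediate (not isolated)
17 | (4S)-7-benzyloxy-2-[4-(benzyloxy)phenyl]-4-(3,5,7,4'-tetra-O-benzylepiafzelechin-8-yl)chroman-2-ol (C2 epimers) | C(c1ccccc1)Oc1ccc(C2(O)C[C@H](c3c(OCc4ccccc4)cc(OCc4ccccc4)c4c3O[C@H](c3ccc(OCc5ccccc5)cc3)[C@H](OCc3ccccc3)C4)c3ccc(OCc4ccccc4)cc3O2)cc1 | intermediate (not isolated)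
18 | (4S)-7-benzyloxy-2-[4-(benzyloxy)phenyl]-4-(3,5,7,4'-tetra-O-benzylepiafzelechin-8-yl)-4H-chromene | C(c1ccccc1)Oc1ccc(C2=C[C@H](c3c(OCc4ccccc4)cc(OCc4ccccc4)c4c3O[C@H](c3ccc(OCc5ccccc5)cc3)[C@H](OCc3ccccc3)C4)c3ccc(OCc4ccccc4)cc3O2)cc1 | intermediate
19 | C3-borane of 20 (BH2 in place of the upper 3-OH, same configuration) | c1ccccc1COc1ccc([C@H]2Oc3cc(OCc4ccccc4)ccc3[C@@H](c3c(OCc4ccccc4)cc(OCc4ccccc4)c4c3O[C@H](c3ccc(OCc5ccccc5)cc3)[C@H](OCc3ccccc3)C4)[C@@H]2B)cc1 | intermediate (not isolated)
20 | hexa-O-benzyl guibourtinidol-(4α→8)-epiafzelechin, (2R,3S,4S)-7-benzyloxy-2-[4-(benzyloxy)phenyl]-4-(3,5,7,4'-tetra-O-benzylepiafzelechin-8-yl)chroman-3-ol | c1ccccc1COc1ccc([C@H]2Oc3cc(OCc4ccccc4)ccc3[C@@H](c3c(OCc4ccccc4)cc(OCc4ccccc4)c4c3O[C@H](c3ccc(OCc5ccccc5)cc3)[C@H](OCc3ccccc3)C4)[C@@H]2O)cc1 | intermediate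
21 | guibourtinidol-(4α→8)-epiafzelechin (CNP0110462.3) | Oc1ccc([C@H]2Oc3cc(O)ccc3[C@@H](c3c(O)cc(O)c4c3O[C@H](c3ccc(O)cc3)[C@H](O)C4)[C@@H]2O)cc1 | target

**Totals**

Total step count: 10. Longest linear sequence: 8 steps (steps 1–5, 8–10).

**Steps most likely to fail**

Step 8 (key step). The hindered, electron-rich enone may insert into the aryl–rhodium bond so slowly that protodeboronation of the electron-rich boronic acid wins, or the catalyst may not fully control the β-face against the lower-unit stereocentres. The fallback sets out from aldehyde 7 and the dilithio phenoxide 13 (generated from 12 as in step 7) and makes the C3–C4 bond instead. Addition of 13 to 7 in THF at −78 °C with neutral aqueous work-up should give the diarylmethanol [4-(benzyloxy)-2-hydroxyphenyl](3,5,7,4'-tetra-O-benzylepiafzelechin-8-yl)methanol F1. Ketone 8 is converted with TMSOTf/Et3N (CH2Cl2, 0 °C) into its silyl enol ether {1-[4-(benzyloxy)phenyl]ethenyloxy}trimethylsilane F2. A BINOL-derived chiral phosphoric acid (TRIP, 5–10 mol %, toluene, −40 °C, both enantiomers to be tried) ionises F1 to the ortho-quinone methide, which F2 attacks at the methide carbon in a Mukaiyama–Michael-type addition. Loss of the silyl group then gives ketone 16, where the route is rejoined (cyclodehydration to 18 as in step 8). If counter-anion control at C4 is incomplete, the C4 epimers are diastereomers and would be separated at 18.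

Step 9. Discrimination between the two faces of the enol ether may be incomplete, or the C3 borane may undergo β-alkoxy elimination with opening of ring C. The fallback sets out from 18. Dihydroxylation (OsO4 5 mol %, NMO, acetone/H2O, 0 °C) anti to the C4 substituent should give the 2,3-cis hemiketal diol (4S)-7-benzyloxy-2-[4-(benzyloxy)phenyl]-4-(3,5,7,4'-tetra-O-benzylepiafzelechin-8-yl)chroman-2,3-diol F3. Ionic reduction (Et3SiH, CF3CO2H, CH2Cl2, −40 °C) through the 2-aryl oxocarbenium ion, with pseudo-axial hydride delivery that leaves the C2 aryl equatorial and trans to O3 (the mode seen when aryl lactols are reduced to β-C-aryl glycosides), should then give 20, where the route is rejoined.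

Step 7. Bromine–lithium exchange on the lithium phenoxide may be incomplete, and the electron-rich ortho-hydroxyarylboronic acid may protodeboronate during acidic isolation. The fallback sets out from 12. Miyaura borylation (Pd(dppf)Cl2 5 mol %, B2pin2 1.3 equiv, KOAc 3 equiv, dioxane, 85 °C), which tolerates free phenols, should give the pinacol boronate 5-(benzyloxy)-2-(4,4,5,5-tetramethyl-1,3,2-dioxaborolan-2-yl)phenol F4. F4 is used in place of 15 under the conditions of step 8 (pinacol esters transmetalate to hydroxorhodium in aqueous KOH), and the route is rejoined at 18.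

**Further compounds**

F1 | step 8 | [4-(benzyloxy)-2-hydroxyphenyl](3,5,7,4'-tetra-O-benzylepiafzelechin-8-yl)methanol (carbinol centre undefined) | OC(c1ccc(OCc2ccccc2)cc1O)c1c(OCc2ccccc2)cc(OCc2ccccc2)c2c1O[C@H](c1ccc(OCc3ccccc3)cc1)[C@H](OCc1ccccc1)C2
F2 | step 8 | {1-[4-(benzyloxy)phenyl]ethenyloxy}trimethylsilane | C=C(O[Si](C)(C)C)c1ccc(OCc2ccccc2)cc1
F3 | step 9 | (4S)-7-benzyloxy-2-[4-(benzyloxy)phenyl]-4-(3,5,7,4'-tetra-O-benzylepiafzelechin-8-yl)chroman-2,3-diol (2,3-cis, both hydroxyls anti to the C4 substituent) | c1ccccc1COc1ccc([C@@]2(O)Oc3cc(OCc4ccccc4)ccc3[C@@H](c3c(OCc4ccccc4)cc(OCc4ccccc4)c4c3O[C@H](c3ccc(OCc5ccccc5)cc3)[C@H](OCc3ccccc3)C4)[C@@H]2O)cc1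
F4 | step 7 | 5-(benzyloxy)-2-(4,4,5,5-tetramethyl-1,3,2-dioxaborolan-2-yl)phenol | Oc1cc(OCc2ccccc2)ccc1B1OC(C)(C)C(C)(C)O1
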